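**Plan**

1. Numbering: the core is a 3,7-dioxabicyclo[3.3.0]octane. Ring 1 is C1–C2(aryl A, 4-hydroxy-3-methoxyphenyl)–O3–C4–C5 and ring 2 is C5–C6(aryl B, 3-hydroxy-4,5-dimethoxyphenyl)–O7–C8–C1. The target is (1R,2S,5R,6S), with both aryl groups exo.
2. Cuts: both phenols are masked as benzyl ethers. O7–C6 and C1–C5 are then cut together, followed by the O3–C4 ether bond. This leaves an oxiranyl carbinol (aryl A half) and a cinnamyl bromide (aryl B half), each from a benzaldehyde and vinylmagnesium bromide.
3. Enabling feature: O7–C8–C1 is the imprint of a terminal oxirane, a temporary ring that serves as radical source at C1 and as latent O7 nucleophile and is consumed in the event. C5 lies 5-exo to C1 through C2–O3–C4. C6 is benzylic and para to the 4-methoxy group of ring B, so it can carry first a radical and then a leaving group.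
4. Forward order: the O3–C4 ether joins the halves, ring 1 arises by radical C1–C5 closure, and ring 2 arises last by O7–C6 closure in the same flask.
5. Stereochemistry: C2 comes from a Sharpless kinetic resolution. C1, C5 and C6 are set in the cascade under control of C2 and of the cis-fused bicycle.

Key step: step 7

Assumption: O-benzylvanillin and 3-hydroxy-4,5-dimethoxybenzaldehyde are taken as commercial, and the sense of the tartrate-controlled resolution is taken from the usual model for secondary allylic alcohols (aryl outranks vinyl, so the enantiomer that reacts fast with D-(−)-diisopropyl tartrate carries the S descriptor).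

**Route**

Step 1
Reactants: 1 4-(benzyloxy)-3-methoxybenzaldehyde
Product: 2 rac-1-[4-(benzyloxy)-3-methoxyphenyl]prop-2-en-1-ol
Conditions: CH2=CHMgBr, THF, −78 to 0 °C; aq NH4Cl
Reagents that add atoms: vinylmagnesium bromide, C=C[Mg]Br
Why: Grignard 1,2-addition of the vinyl nucleophile to the aldehyde should give the allylic alcohol with the aryl ethers untouched, and the new carbinol centre is left racemic on purpose because the next step resolves it.

Step 2
Reactants: 2 rac-1-[4-(benzyloxy)-3-methoxyphenyl]prop-2-en-1-ol
Product: 3 (R)-[4-(benzyloxy)-3-methoxyphenyl][(2S)-oxiran-2-yl]methanol (erythro)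
Conditions: Ti(OiPr)4 (0.2 equiv), D-(−)-DIPT (0.24 equiv), TBHP (0.45 equiv), 4 Å MS, CH2Cl2, −20 °C, stopped near 45 % conversion
Reagents that add atoms: tert-butyl hydroperoxide, CC(C)(C)OO
Why: In this Sharpless kinetic resolution (Ti(OiPr)4–tartrate asymmetric epoxidation of a secondary allylic alcohol) the (S)-carbinol enantiomer should react fast with D-(−)-DIPT and be epoxidised on the face that gives the erythro epoxy alcohol, so the future C2 centre is fixed here by reagent control while the (R)-enantiomer of 2 stays behind and is separated.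

Step 3
Reactants: 4 3-hydroxy-4,5-dimethoxybenzaldehyde
Product: 5 3-(benzyloxy)-4,5-dimethoxybenzaldehyde
Conditions: BnBr, K2CO3, DMF, rt to 60 °C
Reagents that add atoms: benzyl bromide, BrCc1ccccc1
Why: Williamson ether synthesis on the phenoxide should mask the only acidic site of ring B for the organometallic, hydride-base and radical steps that follow, and no stereocentre is formed.

Step 4
Reactants: 5 3-(benzyloxy)-4,5-dimethoxybenzaldehyde
Product: 6 rac-1-[3-(benzyloxy)-4,5-dimethoxyphenyl]prop-2-en-1-ol
Conditions: CH2=CHMgBr, THF, −78 to 0 °C; aq NH4Cl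
Reagents that add atoms: vinylmagnesium bromide, C=C[Mg]Br
Why: Grignard 1,2-addition to the aldehyde should give the 1-arylallyl alcohol, whose racemic carbinol centre does not matter because it is removed in the next step.

Step 5
Reactants: 6 rac-1-[3-(benzyloxy)-4,5-dimethoxyphenyl]prop-2-en-1-ol
Product: 7 1-(benzyloxy)-5-[(1E)-3-bromoprop-1-en-1-yl]-2,3-dimethoxybenzene
Conditions: PBr3 (0.4 equiv), Et2O, −10 to 0 °C; used crude at once
Reagents that add atoms: phosphorus tribromide, BrP(Br)Br
Why: Bromination with allylic transposition (SN2′ or ion-pair collapse of the bromophosphite of a 1-arylallyl alcohol) should place bromide on the terminal carbon because that restores conjugation with the electron-rich ring, which gives the thermodynamic (E)-cinnamyl bromide and removes the carbinol stereocentre.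

Step 6
Reactants: 3 (R)-[4-(benzyloxy)-3-methoxyphenyl][(2S)-oxiran-2-yl]methanol; 7 1-(benzyloxy)-5-[(1E)-3-bromoprop-1-en-1-yl]-2,3-dimethoxybenzene
Product: 8 (2S)-2-[(R)-[4-(benzyloxy)-3-methoxyphenyl]{[(2E)-3-[3-(benzyloxy)-4,5-dimethoxyphenyl]prop-2-en-1-yl]oxy}methyl]oxirane
Conditions: NaH, Bu4NI (cat.), THF, −20 to 0 °C
Reagents that add atoms: none
Why: In this Williamson ether synthesis the sodium alkoxide of 3 should displace the primary allylic bromide by SN2 at low temperature, where Payne rearrangement of the epoxy alkoxide is slow in an aprotic medium, and the carbinol centre is untouched because only its O–H bond reacts.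

Step 7
Reactants: 8 (2S)-2-[(R)-[4-(benzyloxy)-3-methoxyphenyl]{[(2E)-3-[3-(benzyloxy)-4,5-dimethoxyphenyl]prop-2-en-1-yl]oxy}methyl]oxirane
Product: 11 (1R,2S,5R,6S)-2-[4-(benzyloxy)-3-methoxyphenyl]-6-[3-(benzyloxy)-4,5-dimethoxyphenyl]-3,7-dioxabicyclo[3.3.0]octane, via bis-titanated oxolane 9 (not isolated), via iodo-oxolane titanium alkoxide 10 (not isolated)
Conditions: Cp2TiCl2 (2.5 equiv), Zn dust, THF, rt (forms Cp2TiCl); 8 added slowly; then I2 (1.2 equiv), rt to 40 °C; aq Na2S2O3
Reagents that add atoms: none
Why: Cp2TiCl (trivalent titanium) should transfer one electron to the oxirane of 8 and cleave the internal C1–O bond, giving the secondary C1 radical with O7 held on C8 as a tetravalent titanium alkoxide, and this radical closes ring 1 by 5-exo-trig attack on C5 of the cinnamyl ether, the closest known reaction type being the titanocene chloride mediated epoxide-opening radical cyclisation of epoxy allyl ethers to oxolanes. The benzylic C6 radical is then reduced by a second Cp2TiCl to the benzyltitanium species 9, I2 turns its C6–Ti bond into the C6–I bond of 10, and the titanium alkoxide O7 displaces iodide in a 5-exo-tet closure with strong SN1 character, which forms ring 2 as the last ring in a radical-polar crossover. C1 and C5 are set in the radical step by the existing C2 centre, because in the chair-like 5-exo transition state (Beckwith–Houk model) aryl A sits pseudo-equatorial, which puts C8 trans to aryl A on C1 and the C6 side chain cis to C8 on C5, the only arrangement that can bridge to a cis-fused bicycle. C6 is set in the ether closure, where ionisation assisted by the para-methoxy group of ring B should make both C6 epimers of 10 converge and O7 adds so that aryl B ends on the convex (exo) side. The step needs opening at C1 instead of C8 (secured by the more stable secondary radical), 5-exo instead of 6-endo closure (secured by the aryl-stabilised radical terminus at C6) and trans/cis diastereoselection around ring 1 (secured by the single stereocentre C2), while the configuration of the oxirane carbon is irrelevant because it becomes a planar radical.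

Step 8
Reactants: 11 (1R,2S,5R,6S)-2-[4-(benzyloxy)-3-methoxyphenyl]-6-[3-(benzyloxy)-4,5-dimethoxyphenyl]-3,7-dioxabicyclo[3.3.0]octane
Product: 12 (1R,2S,5R,6S)-2-(4-hydroxy-3-methoxyphenyl)-6-(3-hydroxy-4,5-dimethoxyphenyl)-3,7-dioxabicyclo[3.3.0]octane (target)
Conditions: H2 (1 atm), 10 % Pd/C, EtOAc, rt, stopped after uptake of two equivalents of H2
Reagents that add atoms: none
Why: Catalytic hydrogenolysis should cleave the two aryl benzyl ethers much faster than the hindered dialkyl benzylic C–O bonds of the bicycle in a neutral aprotic solvent, so controlled hydrogen uptake frees both phenols without touching the four stereocentres.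

**Compound list**

1 | 4-(benzyloxy)-3-methoxybenzaldehyde | COc1cc(C=O)ccc1OCc1ccccc1 | starting material
2 | rac-1-[4-(benzyloxy)-3-methoxyphenyl]prop-2-en-1-ol | COc1cc(C(O)C=C)ccc1OCc1ccccc1 | intermediate
3 | (R)-[4-(benzyloxy)-3-methoxyphenyl][(2S)-oxiran-2-yl]methanol | COc1cc([C@H]([C@@H]2CO2)O)ccc1OCc1ccccc1 | intermediate
4 | 3-hydroxy-4,5-dimethoxybenzaldehyde | COc1cc(C=O)cc(O)c1OC | starting material
5 | 3-(benzyloxy)-4,5-dimethoxybenzaldehyde | COc1cc(C=O)cc(OCc2ccccc2)c1OC | intermediate
6 | rac-1-[3-(benzyloxy)-4,5-dimethoxyphenyl]prop-2-en-1-ol | COc1cc(C(O)C=C)cc(OCc2ccccc2)c1OC | intermediate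
7 | 1-(benzyloxy)-5-[(1E)-3-bromoprop-1-en-1-yl]-2,3-dimethoxybenzene | COc1cc(/C=C/CBr)cc(OCc2ccccc2)c1OC | intermediate
8 | (2S)-2-[(R)-[4-(benzyloxy)-3-methoxyphenyl]{[(2E)-3-[3-(benzyloxy)-4,5-dimethoxyphenyl]prop-2-en-1-yl]oxy}methyl]oxirane | COc1cc([C@H]([C@@H]2CO2)OC/C=C/c2cc(OCc3ccccc3)c(OC)c(OC)c2)ccc1OCc1ccccc1 | intermediate
9 | bis-titanated oxolane: Cp2Ti(Cl) alkoxide of the (2S,3R,4R)-2-aryl-3-(hydroxymethyl)oxolane whose C4 side chain is CH(aryl B)–TiCp2Cl (C6 epimers) | COc1cc([C@H]2OC[C@H](C([Ti+2]Cl)c3cc(OCc4ccccc4)c(OC)c(OC)c3)[C@@H]2CO[Ti+2]Cl)ccc1OCc1ccccc1.c1cc[cH-]c1.c1cc[cH-]c1.c1cc[cH-]c1.c1cc[cH-]c1 | intermediate (not isolated)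
10 | iodo-oxolane titanium alkoxide: Cp2Ti(Cl) alkoxide of the (2S,3R,4R)-2-aryl-3-(hydroxymethyl)oxolane whose C4 side chain is CH(I)(aryl B) (C6 epimers) | COc1cc([C@H]2OC[C@H](C(I)c3cc(OCc4ccccc4)c(OC)c(OC)c3)[C@@H]2CO[Ti+2]Cl)ccc1OCc1ccccc1.c1cc[cH-]c1.c1cc[cH-]c1 | intermediate (not isolated)
11 | (1R,2S,5R,6S)-2-[4-(benzyloxy)-3-methoxyphenyl]-6-[3-(benzyloxy)-4,5-dimethoxyphenyl]-3,7-dioxabicyclo[3.3.0]octane | COc1cc([C@H]2OC[C@H]3[C@@H]2CO[C@@H]3c2cc(OCc3ccccc3)c(OC)c(OC)c2)ccc1OCc1ccccc1 | intermediate
12 | (1R,2S,5R,6S)-2-(4-hydroxy-3-methoxyphenyl)-6-(3-hydroxy-4,5-dimethoxyphenyl)-3,7-dioxabicyclo[3.3.0]octane | COc1cc([C@H]2OC[C@H]3[C@@H]2CO[C@@H]3c2cc(O)c(OC)c(OC)c2)ccc1O | target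

**Step count and risks**

Total step count: 8. Longest linear sequence: 6 steps (steps 3, 4, 5, 6, 7, 8, from 3-hydroxy-4,5-dimethoxybenzaldehyde).

Steps most likely to fail:

Step 7. The benzylic C6 radical may be lost by hydrogen abstraction from THF or by dimerisation before a second Cp2TiCl captures it, or iodination may not be followed by clean ether closure, so that ring 2 does not close or closes with poor control at C6. Fallback: starting from 8, the titanocene-mediated cyclisation is run alone and quenched with dilute acid, which should give the monocyclic alcohol {(2S,3R,4R)-2-[4-(benzyloxy)-3-methoxyphenyl]-4-[3-(benzyloxy)-4,5-dimethoxybenzyl]oxolan-3-yl}methanol F1. The last ring is then closed by a directed C–H functionalisation, the Suárez hypoiodite reaction (PhI(OAc)2, I2, visible light, CH2Cl2–cyclohexane, rt). The O7-centred radical should abstract hydrogen from C6 through a six-membered transition state, the benzylic radical is oxidised, and the oxygen closes onto it with aryl B exo. The route is rejoined at 11.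

Step 2. The enantiomers of an aryl vinyl carbinol may be poorly discriminated, or the acid-sensitive α-aryl epoxy alcohol may be opened by the titanium alkoxide medium. Fallback: starting from 2, an enzymatic acylative resolution (immobilised Candida antarctica lipase B, vinyl acetate, MTBE, 30 °C) should acylate the (R)-enantiomer to (R)-1-[4-(benzyloxy)-3-methoxyphenyl]prop-2-en-1-yl acetate F3 and leave (S)-1-[4-(benzyloxy)-3-methoxyphenyl]prop-2-en-1-ol F2. After separation, F2 is epoxidised under hydroxyl direction (VO(acac)2 cat., TBHP, CH2Cl2, 0 °C). This should give 3 as the favoured erythro isomer, separated by chromatography from its threo epimer (R)-[4-(benzyloxy)-3-methoxyphenyl][(2R)-oxiran-2-yl]methanol F4. The route is rejoined at 3.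

Step 6. The electron-rich cinnamyl bromide may ionise and decompose, or the sodium alkoxide of 3 may undergo Payne rearrangement, faster than O-alkylation. Fallback: starting from 3, O-allylation with allyl bromide and Ag2O (no free alkoxide, CH2Cl2, rt) should give the allyl ether (2S)-2-{(R)-[4-(benzyloxy)-3-methoxyphenyl](prop-2-en-1-yloxy)methyl}oxirane F5. Starting from 5, Wittig methylenation (Ph3PCH3Br, KOtBu, THF, 0 °C) should give 1-(benzyloxy)-5-ethenyl-2,3-dimethoxybenzene F6. Olefin cross-metathesis of F5 with excess F6 (RuCl2(=CHPh)(PCy3)(H2IMes), the second-generation Grubbs catalyst, CH2Cl2, 40 °C) should then build the (E)-configured C5=C6 bond directly. The route is rejoined at 8.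

**Further compounds**

F1 | step 7 | {(2S,3R,4R)-2-[4-(benzyloxy)-3-methoxyphenyl]-4-[3-(benzyloxy)-4,5-dimethoxybenzyl]oxolan-3-yl}methanol | COc1cc([C@H]2OC[C@H](Cc3cc(OCc4ccccc4)c(OC)c(OC)c3)[C@@H]2CO)ccc1OCc1ccccc1
F2 | step 2 | (S)-1-[4-(benzyloxy)-3-methoxyphenyl]prop-2-en-1-ol | COc1cc([C@H](C=C)O)ccc1OCc1ccccc1
F3 | step 2 | (R)-1-[4-(benzyloxy)-3-methoxyphenyl]prop-2-en-1-yl acetate | COc1cc([C@@H](C=C)OC(C)=O)ccc1OCc1ccccc1
F4 | step 2 | (R)-[4-(benzyloxy)-3-methoxyphenyl][(2R)-oxiran-2-yl]methanol | COc1cc([C@H]([C@H]2CO2)O)ccc1OCc1ccccc1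
F5 | step 6 | (2S)-2-{(R)-[4-(benzyloxy)-3-methoxyphenyl](prop-2-en-1-yloxy)methyl}oxirane | COc1cc([C@H]([C@@H]2CO2)OCC=C)ccc1OCc1ccccc1
F6 | step 6 | 1-(benzyloxy)-5-ethenyl-2,3-dimethoxybenzene | COc1cc(C=C)cc(OCc2ccccc2)c1OC
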